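**Remark:** C-numbers in names and comments are the gibberellane numbers of the target (C7, C19 and C20 are the carboxyl carbons). α and β refer to the usual drawing of the gibberellins (C20 on C10 α, the hydrogens on C5 and C9 β); the SMILES strings define the configurations. The target, the gibberellin of the A series with the number 17, is called the target acid below. Compounds 1, 7 and 12 are taken as purchasable.

## Retrosynthetic overview

1. Target acid ⇐ trimethyl ester 13-silyl ether ⇐ 17-nor-16-ketone (methylenation) ⇐ 11-oxo tetracyclic cycloadduct (C11 carbonyl deleted through its enol triflate).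
2. Key disconnection: C8–C9 and C12–C13 together, by an intramolecular (4+3) cycloaddition of a 2-silyloxyallyl cation (C9–C11–C12) with a ring D cyclopentadiene; rings B and C close in one operation.
3. Enabling feature: in the bicyclo[3.2.1]octane of rings C and D, the bridgeheads C8 and C13 are the 1,4-termini of ring D across the one-carbon bridge C14, and C13/C16 carry the only heteroatom and alkene functions. Ring D is thus a 4-substituted cyclopentane-1,2-dione in disguise, symmetric about C8, whose bis-silyl dienol ether is the 4π partner; the three-carbon bridge C9–C11–C12 is an oxyallyl unit.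
4. Precursor: a ring A triester carrying the dione on C6 and an α-acetoxy methyl ketone on C10. C4 comes from a Cu-catalysed conjugate addition, C5 from CBS reduction and Ireland–Claisen chirality transfer (C5–C6 bond), C10 from a reductive aldol.
5. Ring order: A (purchased ring, decorated) → D (purchased cyclopentene, oxidised to the dione) → B and C together (key step).

Key step: step 12

## Route

Step 1
Reactants: 1 methyl 3-oxocyclohex-1-ene-1-carboxylate
Product: 3 methyl (R)-1-methyl-3-(trifluoromethylsulfonyloxy)cyclohex-2-ene-1-carboxylate, via zinc enolate 2 (not isolated)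
Conditions: Me2Zn, (CuOTf)2·C6H6 (2.5 mol %), chiral sulfonate-bearing imidazolinium salt (N-heterocyclic carbene precursor, 5 mol %), t-BuOMe, −30 °C; then Tf2O, −78 → 0 °C
Reagents that add atoms: dimethylzinc C[Zn]C; triflic anhydride O=S(=O)(OS(=O)(=O)C(F)(F)F)C(F)(F)F
Why: Cu/NHC-catalysed enantioselective conjugate addition of a methyl group to the β-ester enone should set the C4 quaternary centre (ligand enantiomer chosen for R), and O-triflation of the zinc enolate fixes the C5=C10 enol triflate regiochemistry.

Step 2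
Reactants: 3 methyl (R)-1-methyl-3-(trifluoromethylsulfonyloxy)cyclohex-2-ene-1-carboxylate
Product: 4 dimethyl (R)-1-methylcyclohex-2-ene-1,3-dicarboxylate
Conditions: CO (1 atm), MeOH, Pd(OAc)2, dppp, Et3N, DMF, 60 °C
Reagents that add atoms: carbon monoxide [C-]#[O+]; methanol CO
Why: Pd-catalysed methoxycarbonylation of an enol triflate installs the C20 ester on C10.

Step 3
Reactants: 4 dimethyl (R)-1-methylcyclohex-2-ene-1,3-dicarboxylate
Product: 5 dimethyl (R)-1-methyl-4-oxocyclohex-2-ene-1,3-dicarboxylate
Conditions: Rh2(cap)4 (dirhodium tetracaprolactamate, 1 mol %), t-BuOOH (70% aq., 5 equiv), 1,2-dichloroethane, 40 °C, no base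
Reagents that add atoms: tert-butyl hydroperoxide CC(C)(C)OO
Why: Peroxyl-radical allylic C–H oxidation should go to C1, the only allylic methylene (C4 is quaternary), giving the 2-carbomethoxy enone; leaving out base keeps the hydroperoxide anion from epoxidising the doubly activated alkene, whose β-carbon C5 is also shielded by the quaternary C4.

Step 4
Reactants: 5 dimethyl (R)-1-methyl-4-oxocyclohex-2-ene-1,3-dicarboxylate
Product: 6 dimethyl (1R,4S)-4-hydroxy-1-methylcyclohex-2-ene-1,3-dicarboxylate (hydroxyl cis to the C4 ester)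
Conditions: (R)-2-methyl-CBS-oxazaborolidine (20 mol %), catecholborane, toluene, −78 °C
Reagents that add atoms: none
Why: Corey–Bakshi–Shibata 1,2-reduction under catalyst control (the α-substituted alkenyl side acts as the large group) should set the C1 carbinol on the α face.

Step 5
Reactants: 6 dimethyl (1R,4S)-4-hydroxy-1-methylcyclohex-2-ene-1,3-dicarboxylate; 7 2-(cyclopent-3-en-1-yl)acetic acid
Product: 8 dimethyl (1R,4S)-4-[2-(cyclopent-3-en-1-yl)acetoxy]-1-methylcyclohex-2-ene-1,3-dicarboxylate
Conditions: DCC, DMAP (cat.), CH2Cl2, 0 °C → rt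
Reagents that add atoms: none
Why: Steglich esterification attaches the future C6–C7 unit and ring D to the allylic oxygen.

Step 6
Reactants: 8 dimethyl (1R,4S)-4-[2-(cyclopent-3-en-1-yl)acetoxy]-1-methylcyclohex-2-ene-1,3-dicarboxylate
Product: 11 dimethyl (1R,2R)-2-[1-(cyclopent-3-en-1-yl)-2-methoxy-2-oxoethyl]-1-methylcyclohex-3-ene-1,3-dicarboxylate (both C6 epimers), via silyl ketene acetal 9 (not isolated), via acid 10 (not isolated)
Conditions: LiN(i-Pr)2 (LDA), TMSCl, THF, −78 → 60 °C; aq. HCl; then TMSCHN2, MeOH/toluene, rt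
Reagents that add atoms: (trimethylsilyl)diazomethane C[Si](C)(C)C=[N+]=[N-]
Why: The Ireland–Claisen rearrangement is suprafacial, so the α C1–O bond is traded for an α C5–C6 bond (hydrogen on C5 β) next to the quaternary C4 and the alkene moves to C1=C10; C6 is set later.

Step 7
Reactants: 12 methyl 2,2-dimethoxypropanoate
Product: 13 2,2-dimethoxypropanal
Conditions: DIBAL-H (i-Bu2AlH), CH2Cl2, −78 °C; aq. potassium sodium tartrate (KNaC4H4O6)
Reagents that add atoms: none
Why: Partial reduction of an α,α-dialkoxy ester stops at the aldehyde through its stable tetrahedral aluminate.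

Step 8
Reactants: 11 dimethyl (1R,2R)-2-[1-(cyclopent-3-en-1-yl)-2-methoxy-2-oxoethyl]-1-methylcyclohex-3-ene-1,3-dicarboxylate; 13 2,2-dimethoxypropanal
Product: 16 dimethyl (1R,2R,3S)-3-(1-acetoxy-2,2-dimethoxypropyl)-2-[1-(cyclopent-3-en-1-yl)-2-methoxy-2-oxoethyl]-1-methylcyclohexane-1,3-dicarboxylate (epimers at C6 and C9), via potassium enolate 14 (not isolated), via potassium alkoxide 15 (not isolated)
Conditions: K-Selectride (KBH(s-Bu)3), THF, −78 °C; then 13, −78 °C; then Ac2O, −78 → 0 °C
Reagents that add atoms: acetic anhydride CC(=O)OC(C)=O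
Why: Reductive aldol: 1,4-hydride delivery to C1 gives the C10 ester enolate, which should add to the non-enolisable aldehyde on the face trans to the C5 side chain (C9 arm β, C20 ester α), and O-acetylation in the flask blocks retro-aldol and installs the leaving group at C9.

Step 9
Reactants: 16 dimethyl (1R,2R,3S)-3-(1-acetoxy-2,2-dimethoxypropyl)-2-[1-(cyclopent-3-en-1-yl)-2-methoxy-2-oxoethyl]-1-methylcyclohexane-1,3-dicarboxylate
Product: 17 the corresponding cis-3,4-dihydroxycyclopentyl compound (ring D diol; diol configuration immaterial)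
Conditions: OsO4 (2 mol %), NMO, acetone/H2O, rt
Reagents that add atoms: N-methylmorpholine N-oxide C[N+]1([O-])CCOCC1; water O
Why: Upjohn dihydroxylation of the only alkene left in the molecule.

Step 10
Reactants: 17 ring D diol
Product: 19 dimethyl (1R,2R,3S)-3-(1-acetoxy-2-oxopropyl)-2-[1-(3,4-dioxocyclopentyl)-2-methoxy-2-oxoethyl]-1-methylcyclohexane-1,3-dicarboxylate (dione largely as its enol), via ketal dione 18 (not isolated)
Conditions: (COCl)2, DMSO, CH2Cl2, −78 °C; Et3N, → 0 °C; then 1 M HCl, THF, rt
Reagents that add atoms: water O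
Why: Double Swern oxidation of the cis-diol gives the 1,2-dione without C–C cleavage, and aqueous acid unmasks the C11 methyl ketone while the acetate survives.

Step 11
Reactants: 19 dione α-acetoxy ketone
Product: 21 tris-silyl compound with a 3,4-bis(tert-butyldimethylsilyloxy)cyclopenta-1,3-dien-1-yl group on C6 and a 1-acetoxy-2-(tert-butyldimethylsilyloxy)prop-2-enyl group on C10, via dienol ether 20 (not isolated)
Conditions: TBSOTf (3.3 equiv), Et3N, CH2Cl2, −78 → 0 °C; then 40 °C, 2 h; pentane, filtration, used at once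
Reagents that add atoms: tert-butyldimethylsilyl triflate CC(C)(C)[Si](C)(C)OS(=O)(=O)C(F)(F)F
Why: Soft enolisation turns the dione into the 2,3-bis(silyloxy)cyclopentadiene 20 and the ketone into its methyl-side silyl enol ether (the C9 hydrogen is hindered); a thermal [1,5]-hydrogen shift from C8 to C14 (or to C15, the same by the symmetry of the dione) should then give the more substituted diene 21 with C8 as a diene terminus.

Step 12
Reactants: 21 tris-silyl diene allylic acetate
Product: 22 trimethyl 13,16-bis(tert-butyldimethylsilyloxy)-11-oxo-17-norgibberell-15-ene-7,19,20-trioate (configuration of the target at C4, C5, C8, C9, C10 and C13; both C6 epimers)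
Conditions: TMSOTf (20 mol %), 2,6-di-tert-butyl-4-methylpyridine (30 mol %), CH2Cl2 (0.005 M), −78 → −30 °C; aq. NaHCO3
Reagents that add atoms: none
Why: TMSOTf should ionise the allylic acetate to a 2-silyloxyallyl (oxyallyl) cation spanning C9–C11–C12, which is captured by the tethered 1,2-bis(silyloxy)cyclopentadiene across its termini C8 and C13 in an intramolecular (4+3) cycloaddition (concerted, or stepwise by vinylogous Mukaiyama attack of C8 on C9 and closure of the C12 enol ether onto the C13 oxocarbenium ion); the C11 silyl group leaves with acetate so that the promoter turns over. The closest known reaction types are Lewis-acid-triggered intramolecular (4+3) cycloadditions of 2-silyloxyallyl and 2-alkoxyallyl cations with furans or butadienes held on three-atom tethers, and the classical intermolecular oxyallyl cation–cyclopentadiene (4+3) cycloaddition; a tethered silyloxy-cyclopentadiene is a new substrate within this class. Ring B closes by the C8–C9 bond in a 5-exo sense through the C10–C5–C6 tether, and ring C (with the seven-membered ring of the bicyclo[3.2.1]octane) closes by the C12–C13 bond onto the preformed ring D. C9 should be controlled by the ring A chair (trans-diequatorial C9 and C6 arms, W-shaped cation with C11 on the α face beside the axial C10 ester and away from the C1 methylene); C8 should follow from the extended approach, in which the tether lies nearly parallel to the outward bond of the W-shaped cation, C10 ends up on the C14 side of the new bicycle as the target requires, and the bulky C11 silyloxy group stays over C14H2 and away from the C16 silyloxy group; C13 is tied to C8 by the one-carbon bridge. The step needs (4+3) over (3+2) or O-capture, which closure at the oxocarbenium carbon C13 should secure; attack at C9 rather than C12, which the tether secures (five- versus seven-membered ring); and the extended mode, which the tether geometry and the two silyloxy groups should secure.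

Step 13
Reactants: 22 cycloadduct
Product: 23 the C11 enol triflate (C11=C12) of 22
Conditions: KHMDS (KN(SiMe3)2), THF, −78 °C; then PhNTf2, −78 → 0 °C
Reagents that add atoms: N-phenylbis(trifluoromethanesulfonimide) O=S(=O)(N(c1ccccc1)S(=O)(=O)C(F)(F)F)C(F)(F)F
Why: Kinetic deprotonation should occur at C12 because the C9 hydrogen lies between two quaternary carbons, so C9 is not touched and loss of the C13 silyloxy group is excluded (bridgehead alkene).

Step 14
Reactants: 23 enol triflate
Product: 24 trimethyl 13,16-bis(tert-butyldimethylsilyloxy)-17-norgibberella-11,15-diene-7,19,20-trioate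
Conditions: Pd(OAc)2, PPh3, HCO2H, Et3N, DMF, 60 °C
Reagents that add atoms: none
Why: Pd-catalysed formate reduction of the enol triflate removes the C11 oxygen without forming a C11 alkoxide that could lactonise onto C20.

Step 15
Reactants: 24 diene bis-silyl ether
Product: 25 trimethyl 13-(tert-butyldimethylsilyloxy)-16-oxo-17-norgibberell-11-ene-7,19,20-trioate (6β-ester)
Conditions: NaOMe, MeOH, 50 °C
Reagents that add atoms: none
Why: Methanolysis of the silyl enol ether releases the C16 ketone, and the same base should equilibrate C6 to the more stable β-ester (trans to the C5–C4 bond on ring B), converging both epimers, while the silyl group on the C13 oxygen blocks an α-ketol rearrangement.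

Step 16
Reactants: 25 11-ene 16-ketone
Product: 26 trimethyl 13-(tert-butyldimethylsilyloxy)-16-oxo-17-norgibberellane-7,19,20-trioate
Conditions: H2 (1 atm), Pd/C, EtOAc, rt
Reagents that add atoms: none
Why: Hydrogenation of the disubstituted C11=C12 alkene creates no stereocentre and leaves the hindered ketone untouched.

Step 17
Reactants: 26 16-ketone
Product: 27 trimethyl 13-(tert-butyldimethylsilyloxy)gibberell-16-ene-7,19,20-trioate
Conditions: Zn, CH2Br2, TiCl4, THF, 0 °C (pre-formed reagent); then 26, CH2Cl2, rt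
Reagents that add atoms: dibromomethane BrCBr
Why: Lombardo methylenation is non-basic, so the esters, C6 and the α-silyloxy ketone should survive while C17 is added.

Step 18
Reactants: 27 silyl ether
Product: 28 trimethyl 13-hydroxygibberell-16-ene-7,19,20-trioate (trimethyl ester of the target acid)
Conditions: TBAF (Bu4NF), THF, 50 °C
Reagents that add atoms: none
Why: Fluoride cleaves the tertiary bridgehead silyl ether under non-acidic conditions that spare the 13-hydroxy-16-ene unit.

Step 19
Reactants: 28 trimethyl ester of the target acid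
Product: 29 13-hydroxygibberell-16-ene-7,19,20-trioic acid (the target acid)
Conditions: NaSEt, DMF, 100 °C; then 1 M HCl to pH 3, 0 °C
Reagents that add atoms: none
Why: SN2 demethylation by thiolate at the methyl groups frees all three acids, including the hindered axial C19 and C20 esters, and avoids the acid that would rearrange rings C and D.

## Compound list

1 | methyl 3-oxocyclohex-1-ene-1-carboxylate | COC(=O)C1=CC(=O)CCC1 | starting material
2 | methylzinc enolate of methyl (R)-1-methyl-3-oxocyclohexane-1-carboxylate (enolate towards C5) | C[Zn]OC1=C[C@](C)(C(=O)OC)CCC1 | intermediate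
3 | methyl (R)-1-methyl-3-(trifluoromethylsulfonyloxy)cyclohex-2-ene-1-carboxylate | FC(F)(F)S(=O)(=O)OC1=C[C@](C)(C(=O)OC)CCC1 | intermediate
4 | dimethyl (R)-1-methylcyclohex-2-ene-1,3-dicarboxylate | COC(=O)C1=C[C@](C)(C(=O)OC)CCC1 | intermediate
5 | dimethyl (R)-1-methyl-4-oxocyclohex-2-ene-1,3-dicarboxylate | COC(=O)C1=C[C@](C)(C(=O)OC)CCC1=O | intermediate
6 | dimethyl (1R,4S)-4-hydroxy-1-methylcyclohex-2-ene-1,3-dicarboxylate | O[C@H]1CC[C@@](C)(C(=O)OC)C=C1C(=O)OC | intermediate
7 | 2-(cyclopent-3-en-1-yl)acetic acid | OC(=O)CC1CC=CC1 | starting material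
8 | dimethyl (1R,4S)-4-[2-(cyclopent-3-en-1-yl)acetoxy]-1-methylcyclohex-2-ene-1,3-dicarboxylate | O=C(CC1CC=CC1)O[C@H]1CC[C@@](C)(C(=O)OC)C=C1C(=O)OC | intermediate
9 | O-trimethylsilyl ketene acetal of 8 | C[Si](C)(C)OC(=CC1CC=CC1)O[C@H]1CC[C@@](C)(C(=O)OC)C=C1C(=O)OC | intermediate
10 | 2-(cyclopent-3-en-1-yl)-2-[(1R,6R)-2,6-bis(methoxycarbonyl)-6-methylcyclohex-2-en-1-yl]acetic acid (both C6 epimers) | COC(=O)C1=CCC[C@@](C)(C(=O)OC)[C@H]1C(C(=O)O)C1CC=CC1 | intermediate
11 | dimethyl (1R,2R)-2-[1-(cyclopent-3-en-1-yl)-2-methoxy-2-oxoethyl]-1-methylcyclohex-3-ene-1,3-dicarboxylate (both C6 epimers) | COC(=O)C1=CCC[C@@](C)(C(=O)OC)[C@H]1C(C(=O)OC)C1CC=CC1 | intermediate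
12 | methyl 2,2-dimethoxypropanoate | COC(=O)C(C)(OC)OC | starting material
13 | 2,2-dimethoxypropanal | CC(OC)(OC)C=O | intermediate
14 | potassium C10 ester enolate from 1,4-reduction of 11 | COC([O-])=C1CCC[C@@](C)(C(=O)OC)[C@H]1C(C(=O)OC)C1CC=CC1.[K+] | intermediate
15 | potassium C9 alkoxide (aldolate) of 14 with 13 | CC(OC)(OC)C([O-])[C@]1(C(=O)OC)CCC[C@@](C)(C(=O)OC)[C@H]1C(C(=O)OC)C1CC=CC1.[K+] | intermediate
16 | dimethyl (1R,2R,3S)-3-(1-acetoxy-2,2-dimethoxypropyl)-2-[1-(cyclopent-3-en-1-yl)-2-methoxy-2-oxoethyl]-1-methylcyclohexane-1,3-dicarboxylate (epimers at C6 and C9) | CC(OC)(OC)C(OC(C)=O)[C@]1(C(=O)OC)CCC[C@@](C)(C(=O)OC)[C@H]1C(C(=O)OC)C1CC=CC1 | intermediate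
17 | cis-3,4-dihydroxycyclopentyl analogue of 16 (ring D diol) | CC(OC)(OC)C(OC(C)=O)[C@]1(C(=O)OC)CCC[C@@](C)(C(=O)OC)[C@H]1C(C(=O)OC)C1CC(O)C(O)C1 | intermediate
18 | 3,4-dioxocyclopentyl analogue of 16 (C11 dimethyl ketal kept) | CC(OC)(OC)C(OC(C)=O)[C@]1(C(=O)OC)CCC[C@@](C)(C(=O)OC)[C@H]1C(C(=O)OC)C1CC(=O)C(=O)C1 | intermediate
19 | dimethyl (1R,2R,3S)-3-(1-acetoxy-2-oxopropyl)-2-[1-(3,4-dioxocyclopentyl)-2-methoxy-2-oxoethyl]-1-methylcyclohexane-1,3-dicarboxylate | CC(=O)C(OC(C)=O)[C@]1(C(=O)OC)CCC[C@@](C)(C(=O)OC)[C@H]1C(C(=O)OC)C1CC(=O)C(=O)C1 | intermediate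
20 | tris-silyl compound with a 3,4-bis(tert-butyldimethylsilyloxy)cyclopenta-2,4-dien-1-yl group on C6 (sp3 C8) | C=C(O[Si](C)(C)C(C)(C)C)C(OC(C)=O)[C@]1(C(=O)OC)CCC[C@@](C)(C(=O)OC)[C@H]1C(C(=O)OC)C1C=C(O[Si](C)(C)C(C)(C)C)C(O[Si](C)(C)C(C)(C)C)=C1 | intermediate
21 | tris-silyl compound with a 3,4-bis(tert-butyldimethylsilyloxy)cyclopenta-1,3-dien-1-yl group on C6 and a 1-acetoxy-2-(tert-butyldimethylsilyloxy)prop-2-enyl group on C10 | C=C(O[Si](C)(C)C(C)(C)C)C(OC(C)=O)[C@]1(C(=O)OC)CCC[C@@](C)(C(=O)OC)[C@H]1C(C(=O)OC)C1=CC(O[Si](C)(C)C(C)(C)C)=C(O[Si](C)(C)C(C)(C)C)C1 | intermediate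
22 | trimethyl 13,16-bis(tert-butyldimethylsilyloxy)-11-oxo-17-norgibberell-15-ene-7,19,20-trioate (both C6 epimers) | CC(C)(C)[Si](C)(C)OC1=C[C@]23C[C@@]1(O[Si](C)(C)C(C)(C)C)CC(=O)[C@H]2[C@]1(C(=O)OC)CCC[C@@](C)(C(=O)OC)[C@H]1C3C(=O)OC | intermediate
23 | C11 enol triflate of 22 (C11=C12) | CC(C)(C)[Si](C)(C)OC1=C[C@]23C[C@@]1(O[Si](C)(C)C(C)(C)C)C=C(OS(=O)(=O)C(F)(F)F)[C@H]2[C@]1(C(=O)OC)CCC[C@@](C)(C(=O)OC)[C@H]1C3C(=O)OC | intermediate
24 | trimethyl 13,16-bis(tert-butyldimethylsilyloxy)-17-norgibberella-11,15-diene-7,19,20-trioate (both C6 epimers) | CC(C)(C)[Si](C)(C)OC1=C[C@]23C[C@@]1(O[Si](C)(C)C(C)(C)C)C=C[C@H]2[C@]1(C(=O)OC)CCC[C@@](C)(C(=O)OC)[C@H]1C3C(=O)OC | intermediate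
25 | trimethyl 13-(tert-butyldimethylsilyloxy)-16-oxo-17-norgibberell-11-ene-7,19,20-trioate (6β-ester) | O=C1C[C@]23C[C@@]1(O[Si](C)(C)C(C)(C)C)C=C[C@H]2[C@]1(C(=O)OC)CCC[C@@](C)(C(=O)OC)[C@H]1[C@@H]3C(=O)OC | intermediate
26 | trimethyl 13-(tert-butyldimethylsilyloxy)-16-oxo-17-norgibberellane-7,19,20-trioate | O=C1C[C@]23C[C@@]1(O[Si](C)(C)C(C)(C)C)CC[C@H]2[C@]1(C(=O)OC)CCC[C@@](C)(C(=O)OC)[C@H]1[C@@H]3C(=O)OC | intermediate
27 | trimethyl 13-(tert-butyldimethylsilyloxy)gibberell-16-ene-7,19,20-trioate | C=C1C[C@]23C[C@@]1(O[Si](C)(C)C(C)(C)C)CC[C@H]2[C@]1(C(=O)OC)CCC[C@@](C)(C(=O)OC)[C@H]1[C@@H]3C(=O)OC | intermediate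
28 | trimethyl 13-hydroxygibberell-16-ene-7,19,20-trioate (trimethyl ester of the target acid) | C=C1C[C@]23C[C@@]1(O)CC[C@H]2[C@]1(C(=O)OC)CCC[C@@](C)(C(=O)OC)[C@H]1[C@@H]3C(=O)OC | intermediate
29 | 13-hydroxygibberell-16-ene-7,19,20-trioic acid (the target acid) | C=C1C[C@]23C[C@@]1(O)CC[C@H]2[C@]1(C(=O)O)CCC[C@@](C)(C(=O)O)[C@H]1[C@@H]3C(=O)O | target

## Step count and risks

Total step count: 19. Longest linear sequence: 18 steps (1 → 29 through steps 1–6 and 8–19; step 7 is a one-step branch).

Steps most likely to fail: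

1. **Step 12 (key step).** The cation may be captured only once: after the C8–C9 bond forms, the C13 silyl group may be lost before ring C closes. Facial selectivity may also erode if the compact mode competes with the extended one, or if the C11 arm takes the β face at C9.
   Fallback: the two bond formations are separated. Setting out from 21, ionisation in a strongly ionising, weakly Lewis-acidic medium (5 M LiClO4 in Et2O, rt) should stop after alkylation at C8 and give the ring-B-closed 2-silyloxy enone F1, in which the C11 silyl enol ether is kept. A TiCl4-mediated intramolecular Mukaiyama aldol addition (CH2Cl2, −78 °C) of that enol ether (C12) onto the C13 ketone should then close ring C to the 13-hydroxy 11-ketone F2. Silylation of the tertiary alcohol (TBSOTf, 2,6-lutidine) comes back to 22.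

2. **Step 8.** Hydride may be delivered 1,2 instead of 1,4; the C10 enolate may be quenched by proton transfer from the C6 hydrogen; the hindered aldolate may undergo retro-aldol before acylation.
   Fallback: enolate formation and C–C bond formation are separated and made non-basic. Setting out from 11, RhCl(PPh3)3-catalysed 1,4-hydrosilylation with Et3SiH should give the triethylsilyl ketene acetal F3. A BF3·OEt2-mediated Mukaiyama aldol addition to 13 (CH2Cl2, −78 °C) should give the C9 hydroxy ester F4, and acetylation (Ac2O, DMAP) comes back to 16.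

3. **Step 3.** Conversion may be low because the alkene is electron-poor; the product enone may be epoxidised or over-oxidised; the allyl radical may be trapped at C5 with transposition.
   Fallback: C–H oxidation is replaced by halogenation, solvolysis and alcohol oxidation. Setting out from 4, Wohl–Ziegler bromination (NBS, AIBN, PhCF3, 80 °C) should give the C1 allylic bromide F5. Silver-assisted hydrolysis (AgOTf, 2,6-lutidine, acetone/H2O, rt) should give the C1 allylic alcohol F6 as both carbinol epimers, and Dess–Martin oxidation (CH2Cl2, rt) comes back to 5.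

## Further compounds

F1 | step 12 | ring-B-closed enone: C8–C9 bond formed, ring D as 2-(tert-butyldimethylsilyloxy)cyclopent-2-enone (C13 ketone) spiro-fused at C8, C11 silyl enol ether kept on C9 (both C6 epimers) | O=C1C[C@@]2(C=C1O[Si](C)(C)C(C)(C)C)[C@@H](C(O[Si](C)(C)C(C)(C)C)=C)[C@]1(C(=O)OC)CCC[C@@](C)(C(=O)OC)[C@H]1C2C(=O)OC
F2 | step 12 | trimethyl 16-(tert-butyldimethylsilyloxy)-13-hydroxy-11-oxo-17-norgibberell-15-ene-7,19,20-trioate (both C6 epimers) | CC(C)(C)[Si](C)(C)OC1=C[C@]23C[C@@]1(O)CC(=O)[C@H]2[C@]1(C(=O)OC)CCC[C@@](C)(C(=O)OC)[C@H]1C3C(=O)OC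
F3 | step 8 | O-triethylsilyl ketene acetal of the C10 ester from 1,4-hydrosilylation of 11 | CC[Si](CC)(CC)OC(OC)=C1CCC[C@@](C)(C(=O)OC)[C@H]1C(C(=O)OC)C1CC=CC1
F4 | step 8 | dimethyl (1R,2R,3S)-2-[1-(cyclopent-3-en-1-yl)-2-methoxy-2-oxoethyl]-3-(1-hydroxy-2,2-dimethoxypropyl)-1-methylcyclohexane-1,3-dicarboxylate (epimers at C6 and C9) | CC(OC)(OC)C(O)[C@]1(C(=O)OC)CCC[C@@](C)(C(=O)OC)[C@H]1C(C(=O)OC)C1CC=CC1
F5 | step 3 | dimethyl (1R)-4-bromo-1-methylcyclohex-2-ene-1,3-dicarboxylate (both C–Br epimers) | BrC1CC[C@@](C)(C(=O)OC)C=C1C(=O)OC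
F6 | step 3 | dimethyl (1R)-4-hydroxy-1-methylcyclohex-2-ene-1,3-dicarboxylate (both carbinol epimers) | OC1CC[C@@](C)(C(=O)OC)C=C1C(=O)OC
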